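The first addition, J + X → D + Z, takes one J and one X together, so on that step by itself the difference cX − cJ stays at its charged 20.8 mM.

| flask | J | X | temperature | time | remark |
|---|---|---|---|---|---|
| Friday's | 26 mM | 46.8 mM | 90 °C | 15 min |  |
| Thursday's | 26 mM | 46.8 mM |  | 15 min | at 105 °C until 8.0 min, from then on at 90 °C |
| Saturday's | 26 mM | 46.8 mM | 105 °C | 15 min |  |

- the flask that comes out highest in amount of D, in percent of the J charged, or "all alike" when all lie within 1.5 percentage points (Friday's / Thursday's / Saturday's / all alike)
- D at the end, in percent of the J charged, Friday's
- D at the end, in percent of the J charged, Thursday's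
- D at the end, in percent of the J charged, Saturday's

    D → Q (k1 = 0.0027 s⁻¹, Ea1 = 116 kJ mol⁻¹)
    X + D → G + Z (k2 = 0.0044 M⁻¹ s⁻¹, Ea2 = 71.0 kJ mol⁻¹)
    J + X → D + Z (k3 = 0.17 M⁻¹ s⁻¹, Ea3 = 67.0 kJ mol⁻¹)
    X + G → E + Z (k4 = 0.0030 M⁻¹ s⁻¹, Ea4 = 60.0 kJ mol⁻¹)
    (constants at 90 °C)

- the constants hold at 90 °C; other temperatures follow from the activation energies

From that invariant I took the cX that J meets late on: with J small, cX on that step by itself tends to the gap. On the first addition by itself, the ratio cJ/cX falls exponentially at 0.212 min⁻¹, the rate constant of that addition times the gap, which I called the gap constant kf. Once J is small, kf is its pseudo-first-order constant at 90 °C.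

I bracketed Friday's D by treating it as made from J and lost first order. For a rough ceiling, an estimate and no strict bound, I let J fall at kf throughout, with D lost by its decay to Q, and got 19.7%. For a rough floor, again an estimate, I let J fall at the charged rate 0.477 min⁻¹, with D also lost to the second addition at charged cX, a total loss constant of 0.174 min⁻¹, and got 11.4%.

The ratio tightened the ceiling. On the first addition by itself, it put J at 1.89% of its charge at the end. As cX falls, J's decay slows, so J's curve lies under the single exponential through that endpoint, and its D is formed earlier and ages longer. That exponential has the constant 0.265 min⁻¹; with the loss constant taken at cX equal to the gap, 0.167 min⁻¹, the ceiling came down to 16.9%, and my hand stopped there. From 90 °C to 105 °C the decay of D speeds up by a factor 4.6 and the first addition by 2.4, a faster rise, so I expected the hot flasks to hold less D.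

The forecast named Friday's as highest, with D at 14.8% (13.5% to 16%) in Friday's, 0.85% in Thursday's and 0.05% in Saturday's, on the ground that “heat destroys D faster than it makes it”. Its Friday's range lies above my floor and below my ceiling.

The flasks gave D at 14.7% in Friday's, 0.836% in Thursday's and 0.0484% in Saturday's, so Friday's stood highest. At the end of Friday's, with J at 2.04% and D at 14.7%, kf·cJ over the decay rate of D comes to 0.182, and D was being made slower than it was used, at a net ratio of 0.173. In Thursday's, J stood at 0.814% at the change to 90 °C, kf takes that down to 0.184% by the end, and the flask read 0.192%.

(All constants are invented; no experiment stands behind them.)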